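## Analysis of the target

The target is a flavone: a 4H-chromen-4-one (benzo ring A fused to pyranone ring C) carrying a 2,5-dimethoxyphenyl group (ring B) at C2. It has no stereocentre, so the whole problem is one of regiochemistry on ring A. Ring A is penta-substituted: C5 bears a free hydroxyl hydrogen-bonded to the C4 carbonyl, C7 and C8 bear methoxy groups, C8a carries the ring oxygen O1, C4a carries the carbonyl carbon, and only C6 has a hydrogen. The sensitive features are the four aryl methyl ethers, which must survive the unmasking of the 5-hydroxyl, the electron-rich rings A and B, which take up electrophiles easily, and the pyranone, which strong nucleophiles open at C2. The difficulty is that C4a lies between two oxygenated carbons, C5 and C8a, whose oxygens must end differently, one as a free hydroxyl and one in ring C. If they are not told apart, the 5-hydroxy-6,7-dimethoxy isomer results. The strategy rests on C4: this carbonyl carbon is bonded only to C4a of ring A and to C3, so it can be brought in as carbon monoxide between an aryl iodide at C4a and a terminal arylacetylene that supplies C3, C2 and ring B, with the phenol oxygen on C8a closing ring C onto C2.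

## Retrosynthetic reasoning

**15 to 14.** The last bond cut is the O–CH2 bond of a methoxymethyl ether on the C5 oxygen. This oxygen must be masked during ring construction, because a second free hydroxyl next to the iodine-bearing carbon would let either oxygen close ring C and give both the 7,8- and the 6,7-dimethoxy pattern. A benzyl ether would serve equally in the ring-forming step, but its benzylic hydrogens are a second site for the alkyllithium base needed earlier in the sequence, and its removal would call for a strong Lewis acid beside four methyl ethers. The methoxymethyl ether has neither drawback, helps to direct the metalation, and comes off in dilute acid. The forward reaction only has to cleave an acetal.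

**14 to 8, 10 and 11.** Ring C is opened at three bonds: C4a–C4, C4–C3 and O1–C2. This isolates C4 as a one-carbon unit (11), leaves ring A as iodophenol 8, and leaves ring B with C2 and C3 as alkyne 10. The cut is made here because every oxygen of ring A then sits on an ordinary benzene ring before the key step, the two halves are of similar size, and ring B is bought. The classical cut through a 1,3-diketone would need an acetyl group on the crowded C4a carbon of a differentiated resorcinol, which is harder to reach than an iodide. The forward reaction must insert 11 before the alkyne couples, and the closure must give the six-membered ring.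

**8 to 7 to 5.** The hydroxyl on the future C8a is released from a diethylcarbamate (7), and the C–I bond of 7 is traced back to a C–H bond of 5. The carbamate serves twice: it masks the phenol that becomes O1, and it is the strongest metalation director on the ring. In 5 one ortho position of the carbamate is occupied by a methoxy group, so its only ortho hydrogen lies between the carbamate and the methoxymethyl ether. That carbon is the future C4a. The forward reaction has to metalate there and be quenched cold, before the carbamoyl group can migrate.

**5 to 4 to 2 to 1.** The methoxymethyl ether of 5 comes from phenol 4, and the hydroxyl of 4 comes from the formyl group of 2 by Baeyer–Villiger oxidation. The aldehyde of commercial 1 is therefore a latent C5 oxygen. The hydroxyl already present in 1 lies next to a methoxy group, so it becomes O1 next to the C8 methoxy group. The two oxygens that flank the future C4a are thus told apart from the first step: one is carbamoylated in 1, the other is created later and protected differently.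

**10 to 9.** The alkyne is cut at the triple bond back to aldehyde 9 by a one-carbon homologation, which keeps ring B as a commercial 2,5-dimethoxyphenyl unit.

## Alternatives that were turned down

Alternative 1: Ring C is cut at O1–C8a, C4–C4a and O1–C2, so that ring A arrives as an aryne, generated from the silyl triflate A2, and the rest as the propiolic acid A3. Here A2 is 3,5-dimethoxy-2-(trimethylsilyl)phenyl trifluoromethanesulfonate A2, and A3 is 3-(2,5-dimethoxyphenyl)prop-2-ynoic acid A3.
- Forward key step: a fluoride source would release the aryne from A2. The carboxylate oxygen of A3 adds to the aryne carbon remote from the flanking methoxy group, the aryl anion attacks the acyl carbon, and the ortho-acyl phenoxide closes onto the ynone. The product would be 2-(2,5-dimethoxyphenyl)-5,7-dimethoxy-4H-chromen-4-one A1.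
- For it: no palladium and no toxic gas, mild conditions, and the bond O1–C8a is made in the step, so no phenol has to be prepared or protected. On these points it is stronger than the chosen route.
- Against it: A1 lacks the oxygen at C8 and carries the 5-oxygen as a methyl ether. C8 would have to be oxidised afterwards on a ring whose C6 and C8 are both activated, beside an equally electron-rich ring B. The 5-methyl ether would then have to be removed beside four others. That is at least three further steps beyond A1, two of them selectivity problems. Building the C8 oxygen into A2 does not help, because the aryne bond would then have an oxygen substituent on each side and the direction of insertion would no longer be controlled. A2 is also no stock compound and would itself take several steps to prepare.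
- Comparison: the chosen route accepts carbon monoxide (11) and palladium, fixes all four oxygens of ring A before the key step, and needs only an acetal cleavage after it.

Alternative 2: Ring A is cut at C5–C6 and rings C and B are kept. The precursor is racemic methyl 6-(2,5-dimethoxyphenyl)-2-(1-methoxy-2-oxopropyl)-4-oxo-4H-pyran-3-carboxylate A5, a pyranone with an ester on the future C4a and a methoxy ketone chain on the future C8a.
- Forward key step: base would form the methyl ketone enolate of A5 (future C6), which attacks the ester carbon (future C5). The resulting cyclohexanedione tautomerises to the arene and gives 2-(2,5-dimethoxyphenyl)-5,7-dihydroxy-8-methoxy-4H-chromen-4-one A4.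
- For it: the oxygen pattern of ring A follows from the carbon chain and cannot come out as the 6,7-isomer, and no protecting group is needed. Its endgame is better than the chosen one: the 7-hydroxyl of A4 is the more acidic and is not chelated, so one selective O-methylation would finish the synthesis with the 5-hydroxyl free.
- Against it: A5 is a fully substituted pyranone that no simple starting material resembles. Assembling the aryl group, the ester and the oxygenated side chain around it would take more steps than the whole chosen route, on a ring that nucleophiles open. In the key step the base meets a more acidic hydrogen (the methine between ketone, methoxy group and pyranone) before the methyl group, and alkoxide can attack the pyranone. The closure itself is untested on such a substrate.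
- Comparison: the risk would be spread over the synthesis of A5 and the key step. The chosen strategy puts it on one well-known step, with both partners a few steps from commercial aldehydes.

Alternative 3: Ring B is cut at C1'–C2' and C5'–C6'. The chromone arrives as 2-ethynyl-5,7,8-trimethoxy-4H-chromen-4-one A7, and four carbons of ring B with both its oxygens arrive as 2-methoxyfuran A8.
- Forward key step: a Diels–Alder addition of A8 across the alkyne of A7, with the unsubstituted furan terminus bonding to the terminal, electrophilic alkyne carbon, gives an oxanorbornadiene. Its bridge opens, helped by the bridgehead methoxy group, to 2-(5-hydroxy-2-methoxyphenyl)-5,7,8-trimethoxy-4H-chromen-4-one A6.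
- For it: the 2',5'-oxygen pattern is set by the polarity of the cycloaddition, and no carbon monoxide (11) is needed.
- Against it: ring B is the one part of the target that can be bought (as 9), so the key step would be spent where there is no difficulty. All the hard chemistry of rings A and C is still needed to make A7, and by a longer path, since an ethynyl group must be placed on C2 of a finished chromone. A8 is acid-labile and polymerises easily, A7 is also a Michael acceptor at C2, and A6 still needs O-methylation at C5' and selective demethylation at C5.
- Comparison: the chosen route is convergent, shorter, and builds the ring where the substitution is dense.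

Key step: step 7

Remark: the 5-oxygen is carried through ring construction as a methoxymethyl ether, which co-directs the metalation and is removed by dilute acid without risk to the methyl ethers.

## Route

Step 1
Reactants: 1 3-hydroxy-4,5-dimethoxybenzaldehyde
Product: 2 5-formyl-2,3-dimethoxyphenyl N,N-diethylcarbamate
Conditions: Et2NCOCl, K2CO3, MeCN, reflux
Reagents that add atoms: N,N-diethylcarbamoyl chloride, CCN(CC)C(Cl)=O
Why: O-Carbamoylation of the phenoxide by nucleophilic acyl substitution; the aldehyde does not react, and the carbamate is both the mask and the later metalation director for the oxygen that becomes O1.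

Step 2
Reactants: 2 5-formyl-2,3-dimethoxyphenyl N,N-diethylcarbamate
Product: 4 5-hydroxy-2,3-dimethoxyphenyl N,N-diethylcarbamate, via aryl formate 3 (not isolated)
Conditions: mCPBA, CH2Cl2, 0 °C to rt; aq NaHCO3 wash; then K2CO3 (cat.), MeOH, rt
Reagents that add atoms: meta-chloroperoxybenzoic acid (mCPBA), OOC(=O)c1cccc(Cl)c1
Why: Baeyer–Villiger oxidation: in the Criegee adduct the electron-rich aryl group (para-methoxy) should migrate in preference to hydride and give formate 3, which methanol cleaves by transesterification; the N,N-diethylcarbamate is inert to both reagents.

Step 3
Reactants: 4 5-hydroxy-2,3-dimethoxyphenyl N,N-diethylcarbamate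
Product: 5 2,3-dimethoxy-5-(methoxymethoxy)phenyl N,N-diethylcarbamate
Conditions: MOMCl, iPr2NEt, CH2Cl2, 0 °C to rt
Reagents that add atoms: chloromethyl methyl ether (MOMCl), COCCl
Why: O-Alkylation of the phenol by the α-chloro ether (Williamson-type etherification); the acetal formed is stable to the organolithium, the aqueous base and the amine of the following steps.

Step 4
Reactants: 5 2,3-dimethoxy-5-(methoxymethoxy)phenyl N,N-diethylcarbamate
Product: 7 2-iodo-5,6-dimethoxy-3-(methoxymethoxy)phenyl N,N-diethylcarbamate, via aryllithium 6 (not isolated)
Conditions: s-BuLi, TMEDA, THF, −78 °C; then I2, THF, −78 °C to rt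
Reagents that add atoms: iodine, II
Why: Directed ortho-metalation: the carbamate carbonyl binds s-BuLi and delivers it to its only free ortho hydrogen, which also lies next to the methoxymethyl ether, so aryllithium 6 should form at the carbon that becomes C4a; iodine traps it at −78 °C, before the anionic ortho-Fries shift of the carbamoyl group can set in.

Step 5
Reactants: 7 2-iodo-5,6-dimethoxy-3-(methoxymethoxy)phenyl N,N-diethylcarbamate
Product: 8 2-iodo-5,6-dimethoxy-3-(methoxymethoxy)phenol
Conditions: NaOH, EtOH/H2O, reflux; then aq NH4Cl
Reagents that add atoms: none
Why: Base hydrolysis of the aryl carbamate: hydroxide attacks the carbonyl and expels the phenoxide, and the carbamic acid salt breaks down to diethylamine and carbonate; the acetal, the aryl iodide and the methyl ethers are inert to aqueous base, and the near-neutral work-up spares the methoxymethyl ether.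

Step 6
Reactants: 9 2,5-dimethoxybenzaldehyde
Product: 10 2-ethynyl-1,4-dimethoxybenzene
Conditions: dimethyl (1-diazo-2-oxopropyl)phosphonate, K2CO3, MeOH, 0 °C to rt
Reagents that add atoms: dimethyl (1-diazo-2-oxopropyl)phosphonate (Ohira–Bestmann reagent), COP(=O)(OC)C(=[N+]=[N-])C(C)=O
Why: Seyferth–Gilbert homologation in the Ohira–Bestmann version: methoxide removes the acetyl group of the reagent, the diazomethylphosphonate anion olefinates the aldehyde (Horner–Wadsworth–Emmons), and the diazoalkene loses nitrogen and rearranges by a 1,2-hydrogen shift to the terminal alkyne.

Step 7
Reactants: 8 2-iodo-5,6-dimethoxy-3-(methoxymethoxy)phenol; 10 2-ethynyl-1,4-dimethoxybenzene; 11 carbon monoxide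
Product: 14 2-(2,5-dimethoxyphenyl)-7,8-dimethoxy-5-(methoxymethoxy)-4H-chromen-4-one, via ynone 12 (not isolated), via enaminone 13 (not isolated)
Conditions: PdCl2(PPh3)2 (5 mol %), CO (1 atm, balloon), Et2NH (5 equiv), DMF, 50 °C, no CuI
Reagents that add atoms: carbon monoxide (compound 11), [C-]#[O+]
Why: PdCl2(PPh3)2 is reduced in the flask to zerovalent palladium, which inserts into the C–I bond of 8; CO then inserts into the aryl–palladium bond to give an aroylpalladium iodide, a migration that is fast for an electron-rich, doubly ortho-substituted aryl group. Alkyne 10, deprotonated on palladium with the help of Et2NH, replaces iodide, and reductive elimination should give ynone 12 with the new bonds C4a–C4 and C4–C3. Et2NH adds to the ynone in a conjugate sense to give enaminone 13, and the phenol oxygen then attacks C2 in a 6-endo-trig addition followed by loss of the amine, which forms O1–C2 and closes ring C. The closest known reaction type is the palladium-catalysed carbonylative Sonogashira coupling and annulation of 2-iodophenols with terminal arylacetylenes to flavones. Three selectivities are needed: carbonylation before alkynylation (otherwise a 2-arylbenzofuran forms), six- over five-membered closure (otherwise an aurone forms), and the right oxygen pattern on ring A. The first is secured by the CO atmosphere, the absence of CuI and the electron-rich aryl group; the second by the amine, since the enaminone no longer has the triple bond that a 5-exo attack needs; the third by the substrate, because iodine sits between the free hydroxyl and the protected one and only the free hydroxyl can close. No stereocentre is formed.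

Step 8
Reactants: 14 2-(2,5-dimethoxyphenyl)-7,8-dimethoxy-5-(methoxymethoxy)-4H-chromen-4-one
Product: 15 2-(2,5-dimethoxyphenyl)-5-hydroxy-7,8-dimethoxy-4H-chromen-4-one (5-hydroxy-7,8,2',5'-tetramethoxyflavone)
Conditions: HCl in MeOH (1.25 M), 40 °C
Reagents that add atoms: none
Why: Acid-catalysed cleavage of the methoxymethyl acetal, with the oxocarbenium ion captured by methanol; the ether next to the C4 carbonyl is the most labile oxygen substituent present, and aryl methyl ethers and the flavone core do not react with dilute methanolic acid, so the hydrogen-bonded 5-hydroxyl should be freed without change at C7, C8, C2' or C5'.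

## Compound list

1 | 3-hydroxy-4,5-dimethoxybenzaldehyde | COc1cc(C=O)cc(O)c1OC | starting material
2 | 5-formyl-2,3-dimethoxyphenyl N,N-diethylcarbamate | CCN(CC)C(=O)Oc1cc(C=O)cc(OC)c1OC | intermediate
3 | 3-[(diethylcarbamoyl)oxy]-4,5-dimethoxyphenyl formate | CCN(CC)C(=O)Oc1cc(OC=O)cc(OC)c1OC | intermediate
4 | 5-hydroxy-2,3-dimethoxyphenyl N,N-diethylcarbamate | CCN(CC)C(=O)Oc1cc(O)cc(OC)c1OC | intermediate
5 | 2,3-dimethoxy-5-(methoxymethoxy)phenyl N,N-diethylcarbamate | CCN(CC)C(=O)Oc1cc(OCOC)cc(OC)c1OC | intermediate
6 | [2-(diethylcarbamoyloxy)-3,4-dimethoxy-6-(methoxymethoxy)phenyl]lithium | [Li]c1c(OCOC)cc(OC)c(OC)c1OC(=O)N(CC)CC | intermediate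
7 | 2-iodo-5,6-dimethoxy-3-(methoxymethoxy)phenyl N,N-diethylcarbamate | CCN(CC)C(=O)Oc1c(I)c(OCOC)cc(OC)c1OC | intermediate
8 | 2-iodo-5,6-dimethoxy-3-(methoxymethoxy)phenol | Oc1c(I)c(OCOC)cc(OC)c1OC | intermediate
9 | 2,5-dimethoxybenzaldehyde | COc1ccc(OC)c(C=O)c1 | starting material
10 | 2-ethynyl-1,4-dimethoxybenzene | C#Cc1cc(OC)ccc1OC | intermediate
11 | carbon monoxide | [C-]#[O+] | starting material
12 | 3-(2,5-dimethoxyphenyl)-1-[2-hydroxy-3,4-dimethoxy-6-(methoxymethoxy)phenyl]prop-2-yn-1-one | O=C(C#Cc1cc(OC)ccc1OC)c1c(O)c(OC)c(OC)cc1OCOC | intermediate
13 | 3-(diethylamino)-3-(2,5-dimethoxyphenyl)-1-[2-hydroxy-3,4-dimethoxy-6-(methoxymethoxy)phenyl]prop-2-en-1-one (C=C geometry not fixed; the push-pull alkene isomerises freely) | CCN(CC)C(=CC(=O)c1c(O)c(OC)c(OC)cc1OCOC)c1cc(OC)ccc1OC | intermediate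
14 | 2-(2,5-dimethoxyphenyl)-7,8-dimethoxy-5-(methoxymethoxy)-4H-chromen-4-one | O=c1cc(-c2cc(OC)ccc2OC)oc2c(OC)c(OC)cc(OCOC)c12 | intermediate
15 | 2-(2,5-dimethoxyphenyl)-5-hydroxy-7,8-dimethoxy-4H-chromen-4-one | COc1ccc(OC)c(-c2cc(=O)c3c(O)cc(OC)c(OC)c3o2)c1 | target

## Step count and least certain steps

Total: 8 steps. Longest linear sequence: 7 steps (steps 1, 2, 3, 4, 5, 7 and 8); step 6 is a one-step branch.

**Step 7 (key step).** Oxidative addition at an iodide flanked by two oxygens on an electron-rich ring may be slow, so the catalyst could decay under CO before turnover. Coupling of the alkyne before CO insertion would lead on to 5-endo closure to a benzofuran. Et2NH could capture the aroylpalladium species (aminocarbonylation). If amine addition to the ynone lags, 5-exo closure to an aurone could compete. The fallback replaces the palladium step by an anionic acylation. It sets out from 8 and 10 and comes back to the route at 14. Alkyne 10 is lithiated (n-BuLi, THF, −78 °C) and treated with N-methoxy-N-methylcarbamoyl chloride to give 3-(2,5-dimethoxyphenyl)-N-methoxy-N-methylprop-2-ynamide F1. Phenol 8 is treated with n-BuLi (2.2 equiv, THF, −78 °C), which forms the phenoxide and exchanges iodine for lithium, and the dianion is acylated with F1. Work-up should give ynone 12, now isolated. Warming 12 with Et2NH in EtOH should close ring C through 13 and give 14.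

**Step 4.** The aryllithium may undergo carbamoyl migration (anionic ortho-Fries) if it warms before the quench, and some metalation may occur at the other doubly flanked C–H, between the methoxymethyl ether and a methoxy group. The fallback installs iodine by electrophilic substitution before the oxidation. It sets out from 1 and comes back to the route at 8, and so also bypasses step 5. Iodination of 1 with ICl in pyridine should go ortho to the hydroxyl, at the carbon between OH and CHO that is also para to the 5-methoxy group, and give 3-hydroxy-2-iodo-4,5-dimethoxybenzaldehyde F2. Acylation of F2 with PivCl and Et3N gives 3-formyl-2-iodo-5,6-dimethoxyphenyl 2,2-dimethylpropanoate F3. Baeyer–Villiger oxidation of F3 with mCPBA in CH2Cl2 gives 3-(formyloxy)-2-iodo-5,6-dimethoxyphenyl 2,2-dimethylpropanoate F4, which KHCO3 in MeOH cleaves in the same flask to 3-hydroxy-2-iodo-5,6-dimethoxyphenyl 2,2-dimethylpropanoate F5. MOMCl and iPr2NEt convert F5 into 2-iodo-5,6-dimethoxy-3-(methoxymethoxy)phenyl 2,2-dimethylpropanoate F6, and NaOMe in MeOH removes the pivalate from F6 to return 8. The price is reliance on the site selectivity of the iodination, since the other open carbon of 1 is para to the hydroxyl, and on the aryl iodide surviving the peracid.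

**Step 5.** Hydrolysis of a carbamate hemmed in by iodine and a methoxy group may be sluggish, and long heating in base invites loss of iodine. The fallback is reductive cleavage in place of hydrolysis: 7 is treated with Cp2Zr(H)Cl in THF at rt, which adds hydride to the carbamate carbonyl. The adduct collapses to the zirconium phenoxide and N,N-diethylformamide, and aqueous work-up gives 8. This runs from 7 to 8 and makes no compound outside the compound list, so its line below is F0.

**Step 6.** Olefination of the ortho-substituted, electron-rich aldehyde by the diazophosphonate anion may be incomplete, and the small alkyne is easily lost on concentration. The fallback is a Corey–Fuchs sequence that sets out from 9 and comes back at 10: CBr4 and PPh3 in CH2Cl2 give 2-(2,2-dibromoethenyl)-1,4-dimethoxybenzene F7, and n-BuLi (2 equiv, THF, −78 °C) followed by water converts F7 into 10 by elimination and lithium–bromine exchange.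

## Further compounds

F1 | step 7 | 3-(2,5-dimethoxyphenyl)-N-methoxy-N-methylprop-2-ynamide | CON(C)C(=O)C#Cc1cc(OC)ccc1OC
F2 | step 4 | 3-hydroxy-2-iodo-4,5-dimethoxybenzaldehyde | O=Cc1cc(OC)c(OC)c(O)c1I
F3 | step 4 | 3-formyl-2-iodo-5,6-dimethoxyphenyl 2,2-dimethylpropanoate | CC(C)(C)C(=O)Oc1c(I)c(C=O)cc(OC)c1OC
F4 | step 4 | 3-(formyloxy)-2-iodo-5,6-dimethoxyphenyl 2,2-dimethylpropanoate | CC(C)(C)C(=O)Oc1c(I)c(OC=O)cc(OC)c1OC
F5 | step 4 | 3-hydroxy-2-iodo-5,6-dimethoxyphenyl 2,2-dimethylpropanoate | CC(C)(C)C(=O)Oc1c(I)c(O)cc(OC)c1OC
F6 | step 4 | 2-iodo-5,6-dimethoxy-3-(methoxymethoxy)phenyl 2,2-dimethylpropanoate | CC(C)(C)C(=O)Oc1c(I)c(OCOC)cc(OC)c1OC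
F0 | step 5 | none | none
F7 | step 6 | 2-(2,2-dibromoethenyl)-1,4-dimethoxybenzene | COc1ccc(OC)c(C=C(Br)Br)c1
A1 | alternative 1 | 2-(2,5-dimethoxyphenyl)-5,7-dimethoxy-4H-chromen-4-one | O=c1cc(-c2cc(OC)ccc2OC)oc2cc(OC)cc(OC)c12
A2 | alternative 1 | 3,5-dimethoxy-2-(trimethylsilyl)phenyl trifluoromethanesulfonate | COc1cc(OC)c([Si](C)(C)C)c(OS(=O)(=O)C(F)(F)F)c1
A3 | alternative 1 | 3-(2,5-dimethoxyphenyl)prop-2-ynoic acid | OC(=O)C#Cc1cc(OC)ccc1OC
A4 | alternative 2 | 2-(2,5-dimethoxyphenyl)-5,7-dihydroxy-8-methoxy-4H-chromen-4-one | O=c1cc(-c2cc(OC)ccc2OC)oc2c(OC)c(O)cc(O)c12
A5 | alternative 2 | methyl 6-(2,5-dimethoxyphenyl)-2-(1-methoxy-2-oxopropyl)-4-oxo-4H-pyran-3-carboxylate (racemic) | COC(=O)c1c(C(OC)C(C)=O)oc(-c2cc(OC)ccc2OC)cc1=O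
A6 | alternative 3 | 2-(5-hydroxy-2-methoxyphenyl)-5,7,8-trimethoxy-4H-chromen-4-one | O=c1cc(-c2cc(O)ccc2OC)oc2c(OC)c(OC)cc(OC)c12
A7 | alternative 3 | 2-ethynyl-5,7,8-trimethoxy-4H-chromen-4-one | C#Cc1cc(=O)c2c(OC)cc(OC)c(OC)c2o1
A8 | alternative 3 | 2-methoxyfuran | COc1ccco1
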